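Between 10.0 min and 15.0 min the crystals D gain 0.0257 M/min in the zeta run and 0.0432 M/min in the alpha run, while dissolved E (E minus D, since E counts the crystals too) averages 0.151 M and 0.218 M.

| flask | X | remark | time |
|---|---|---|---|
| zeta | 1.1 M | run made earlier |  |
| alpha | 1.8 M | run made earlier |  |
| flask | 0.80 M |  | 15 min |

| run | time / min | E / % | D / % |
|---|---|---|---|
| zeta | 3.00 | 13.2 | 0.8 |
| zeta | 6.00 | 24.5 | 9.5 |
| zeta | 10.0 | 34.5 | 20.2 |
| zeta | 12.0 | 39.3 | 26.5 |
| zeta | 15.0 | 45.0 | 31.9 |
| alpha | 3.00 | 12.9 | 2.9 |
| alpha | 6.00 | 23.2 | 8.8 |
| alpha | 10.0 | 34.4 | 20.3 |
| alpha | 12.0 | 36.9 | 25.8 |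
| alpha | 15.0 | 42.4 | 32.3 |

(scatter of a reading: 0.5 percentage points)

- the E and D together standing at 15 min, as a percentage of the X charged
- concentration of E in solution at 15 min, in percent of saturation

- for E the D are counted in
- as a solid, counted per litre of solution: D
- the numbers in the tables scatter with a standard deviation of 0.5 percentage points

How does growth follow dissolved E? I draw a straight line through these two readings. Its inverse slope, 3.84 min, is the excess of dissolved E over saturation divided by the growth rate of D: the crystal lag. Growth reaches zero at a saturation I read as 0.0518 M, roughly, given the scatter.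

Does the lag apply to the flask? It is shorter than 15 min, so I let growth keep pace with making: supersaturation equals making rate times lag.

How fast does the flask make E? The runs reach 45.0% and 42.4% despite different charges, so I take the zeta curve. That gives y near 45.0%, and the zeta slope from 10.0 min to 15.0 min, put on the flask's charge, gives a rate of 0.0168 M/min.

My first answer is dissolved E at saturation. Going round once more adds 0.0646 M, giving 0.116 M, or 225% of saturation. D in the flask is then 30.5% by my reckoning, so I expect crystals to stand there.

The forecast says 44% and 125%: "the solution stays supersaturated, and more so where E forms faster". We part on saturation.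

The flask gives 46.6% and 276%. At 15.0 min its dissolved E is made at 0.812 of the rate at which it is used up, each step taken net and going into crystals counted as use.

    X ⇌ E + J (K = 0.327 M, k = 0.0497 /min)
    D ⇌ E, rate k2*(cs2 - [E]) while solid is left; crystals form when [E] > cs2 (solubility = 42.0 mM, k = 0.244 /min)

At 15.0 min the flask holds 0.116 M dissolved, against my 0.116 M. The same charge left until 60.0 min makes E at 0.00413 M/min on average after 30.0 min. With that average the lag gives me 0.0677 M dissolved, and at 60.0 min that flask holds 0.0525 M.

(The earlier runs and the new flask are simulated for an exercise; noise was put on by code.)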